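**Plan**

1. Cuts, in retrosynthetic order: the acetate; the bond from the dione CH to the carbonyl beside the CMe2-bearing ring carbon (dione back to a γ-ylidene butenolide); the CH2–C(=CH2) bond of the macrocycle; the ylidene C=C (butenolide + enal); the ring CH2–CH2 and CH–CMe2 bonds of the cyclohexene (diene + acrolein); in the side chain the trisubstituted C=C and the carbinol–CH2 bond.
2. Enabling feature: the six-membered ring has one double bond, the tetrasubstituted C=C it shares with the five-membered ring, flanked by the CMe2 carbon and the allylic CH2. This is a Diels–Alder retron whose diene is the pair of exocyclic C=C bonds (=CH2 and =CMe2) on adjacent carbons of a five-membered lactone, which holds it s-cis.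
3. Forward ring order: butyrolactone diene 8, then the cyclohexene (step 4), then side-chain union at the lactone γ-carbon, then a 13-membered carbocycle (B-alkyl Suzuki–Miyaura), then contraction to the cyclopentenedione and the 12-membered ring, then the acetate.
4. Stereochemistry: the ring CH comes from the imidazolidinone-catalysed Diels–Alder reaction, the carbinol carbon from asymmetric 2-bromoallylboration of acrolein, the (E)-alkene from cross-metathesis, and the dione CH from equilibration.

Key step: step 4

Remark: the CH between the two ring carbonyls is a readily exchanged 1,3-dicarbonyl methine; its configuration in the target is assumed to be the one favoured at equilibrium in the macrocycle and is set by equilibration in step 11.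

**Route**

Step 1
Reactants: 1 4-methyl hydrogen itaconate
Product: 3 4-methylideneoxolan-2-one, via hydroxy ester 2 (not isolated)
Conditions: BH3·SMe2 (1.05 equiv), THF, -10 °C to rt; MeOH then H2O; TsOH (catalytic), CH2Cl2, rt
Reagents that add atoms: none
Why: Borane reduces the free carboxylic acid faster than the ester or the conjugated 1,1-disubstituted alkene, and the γ-hydroxy ester 2 closes to the five-membered lactone under acid catalysis (chemoselective borane reduction followed by lactonisation).

Step 2
Reactants: 3 4-methylideneoxolan-2-one; 4 acetone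
Product: 6 rac-3-(2-hydroxypropan-2-yl)-4-methylideneoxolan-2-one, via lithium dienolate 5 (not isolated)
Conditions: LiN(iPr)2, THF, -78 °C; 4, -78 °C; AcOH quench at -78 °C
Reagents that add atoms: none
Why: Kinetic deprotonation of the CH2 between the lactone carbonyl and the exocyclic alkene gives dienolate 5, which should add to acetone through its α-carbon at low temperature (lithium enolate aldol addition), the new centre being racemic and removed in step 3.

Step 3
Reactants: 6 rac-3-(2-hydroxypropan-2-yl)-4-methylideneoxolan-2-one
Product: 8 4-methylidene-3-(propan-2-ylidene)oxolan-2-one, via mesylate 7 (not isolated)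
Conditions: MsCl, Et3N (4 equiv), CH2Cl2, 0 °C to rt
Reagents that add atoms: none
Why: Mesylation of the tertiary alcohol and E1cB loss of methanesulfonate through the doubly activated α-hydrogen should give the conjugated isopropylidene lactone (mesylation/elimination), whose two exocyclic alkenes form the s-cis diene; it is used without heating to avoid a 1,5-hydrogen shift.

Step 4
Reactants: 8 4-methylidene-3-(propan-2-ylidene)oxolan-2-one; 9 acrolein
Product: 12 (6R)-7,7-dimethyl-1-oxo-1,3,4,5,6,7-hexahydroisobenzofuran-6-carbaldehyde, via acrolein iminium ion 10 (not isolated), via cycloadduct iminium ion 11 (not isolated)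
Conditions: (5S)-5-benzyl-2,2,3-trimethylimidazolidin-4-one hydrochloride (20 mol%), 9 (3 equiv), MeCN/H2O 95:5, -10 °C to rt
Reagents that add atoms: water O
Why: Acrolein is activated as iminium ion 10 and the ring-locked s-cis diene of 8 adds in an asynchronous [4+2] cycloaddition (organocatalytic Diels–Alder reaction), after which hydrolysis of 11 releases 12 and the amine. The closest known reaction type is the imidazolidinone-catalysed Diels–Alder reaction of acrolein with simple dienes. The cyclohexene closes in the suprafacial 4π+2π mode, the CH2–CH2 bond between the diene methylene and the β-carbon of acrolein leading and the CH–CMe2 bond following. The only new stereocentre, the ring CH, is set by the catalyst: in the (E)-iminium ion the benzyl group covers the Re face of the α-carbon, so the CMe2 terminus bonds to the Si face, which corresponds to (R); endo and exo approach give the same product because both diene termini carry identical substituents. The step needs regioselectivity (formyl-bearing carbon next to CMe2), and the diene secures it: the unhindered, non-acylated methylene is its nucleophilic terminus, and bonding there leaves allyl-cation character on the gem-dimethyl carbon, whereas the reverse orientation would place it beside the lactone carbonyl.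

Step 5
Reactants: 12 (6R)-7,7-dimethyl-1-oxo-1,3,4,5,6,7-hexahydroisobenzofuran-6-carbaldehyde
Product: 13 (6S)-6-ethenyl-7,7-dimethyl-4,5,6,7-tetrahydroisobenzofuran-1(3H)-one
Conditions: Ph3PCH3Br, KN(SiMe3)2, THF, -78 °C to 0 °C
Reagents that add atoms: methyltriphenylphosphonium bromide C[P+](c1ccccc1)(c1ccccc1)c1ccccc1.[Br-]
Why: Wittig methylenation of the aldehyde at low temperature should outrun enolisation of the hindered α-centre and attack on the lactone, so the stereocentre is kept (its descriptor changes to S by priority only).

Step 6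
Reactants: 9 acrolein; 14 propadiene
Product: 17 (3S)-5-bromohexa-1,5-dien-3-ol, via 2-bromoallylborane 15 (not isolated), via borinate ester 16 (not isolated)
Conditions: B-bromodiisopinocampheylborane (prepared from (+)-α-pinene and BH2Br·SMe2), 14, CH2Cl2, -78 °C to -20 °C; 9, -78 °C; NaOH, H2O2, 0 °C
Reagents that add atoms: B-bromodiisopinocampheylborane BrB([C@@H]1C[C@@H]2C[C@H]([C@H]1C)C2(C)C)[C@@H]1C[C@@H]2C[C@H]([C@H]1C)C2(C)C
Why: Bromoboration of the allene gives 2-bromoallylborane 15, which should add to acrolein through a chair six-membered transition state (asymmetric allylboration), the isopinocampheyl groups from (+)-α-pinene directing attack to the aldehyde face that gives the (S)-carbinol.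

Step 7
Reactants: 17 (3S)-5-bromohexa-1,5-dien-3-ol
Product: 18 {[(3S)-5-bromohexa-1,5-dien-3-yl]oxy}(tert-butyl)dimethylsilane
Conditions: TBSCl, imidazole, DMF, rt
Reagents that add atoms: tert-butyldimethylsilyl chloride CC(C)(C)[Si](C)(C)Cl
Why: Silylation of the secondary allylic alcohol (silyl ether protection) gives a group that should survive amine base, borane, palladium and methoxide and is removed by fluoride at the end.

Step 8
Reactants: 18 {[(3S)-5-bromohexa-1,5-dien-3-yl]oxy}(tert-butyl)dimethylsilane; 19 methacrolein
Product: 20 (2E,4S)-6-bromo-4-[(tert-butyldimethylsilyl)oxy]-2-methylhepta-2,6-dienal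
Conditions: second-generation Hoveyda–Grubbs catalyst RuCl2(H2IMes)(=CH-C6H4-2-OiPr) (5 mol%), 19 (8 equiv), CH2Cl2, 40 °C
Reagents that add atoms: none
Why: Cross-metathesis of the monosubstituted alkene with excess methacrolein should give the (E)-trisubstituted enal under thermodynamic control, while the 2-bromo-1,1-disubstituted alkene is a poor metathesis partner and is expected to remain.

Step 9
Reactants: 13 (6S)-6-ethenyl-7,7-dimethyl-4,5,6,7-tetrahydroisobenzofuran-1(3H)-one; 20 (2E,4S)-6-bromo-4-[(tert-butyldimethylsilyl)oxy]-2-methylhepta-2,6-dienal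
Product: 23 (3Z,6S)-3-[(2E,4S)-6-bromo-4-(tert-butyldimethylsilyloxy)-2-methylhepta-2,6-dien-1-ylidene]-6-ethenyl-7,7-dimethyl-4,5,6,7-tetrahydroisobenzofuran-1(3H)-one, via silyloxyfuran 21 (not isolated), via silylated aldol 22 (not isolated)
Conditions: TBSOTf (1.3 equiv), iPr2NEt (1.5 equiv), CH2Cl2, 0 °C; 20, -78 °C to 0 °C; DBU (3 equiv), rt
Reagents that add atoms: none
Why: Soft enolisation gives 2-silyloxyfuran 21, which should add through its free 5-position to the aldehyde (vinylogous Mukaiyama aldol addition), and DBU then eliminates silanol from 22 to the thermodynamically preferred (Z)-γ-ylidene butenolide, whose geometry has no consequence later.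

Step 10
Reactants: 23 (Z)-γ-ylidene butenolide
Product: 25 macrocyclic ylidene butenolide (13-membered carbocycle), via alkylborane 24 (not isolated)
Conditions: 9-BBN (1.5 equiv), THF, 0 °C to rt; H2O; slow addition to PdCl2(dppf) (20 mol%), AsPh3 (20 mol%), Cs2CO3 (3 equiv), DMF/THF/H2O, 50 °C, 1 mM
Reagents that add atoms: none
Why: 9-BBN should hydroborate the monosubstituted ethenyl group much faster than the bromoalkene, the electron-poor ylidene diene or the tetrasubstituted alkene, and the intramolecular B-alkyl Suzuki–Miyaura coupling with the 2-bromoalkene under high dilution closes the 13-membered ring and installs the exocyclic methylene.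

Step 11
Reactants: 25 macrocyclic ylidene butenolide
Product: 27 tert-butyldimethylsilyl ether of deacetylcespitularin K, via keto ester 26 (not isolated)
Conditions: NaOMe (3 equiv), MeOH/THF, 0 °C to rt; aqueous HCl to pH 3, 0 °C
Reagents that add atoms: none
Why: Methoxide opens the enol lactone to keto ester 26, whose ketone enolate closes onto the ester in a 5-exo Dieckmann-type condensation (ylidene butenolide to cyclopent-4-ene-1,3-dione rearrangement), contracting the carbocycle to 12 members; the stable dione enolate should drive the reaction and outrun loss of the allylic silyloxy group, and its equilibrating protonation sets the CH between the carbonyls as assumed.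

Step 12
Reactants: 27 tert-butyldimethylsilyl ether of deacetylcespitularin K
Product: 28 deacetylcespitularin K
Conditions: HF·pyridine, pyridine, THF, 0 °C to rt
Reagents that add atoms: none
Why: Buffered acidic fluoride should cleave the silyl ether (desilylation) without exposing the acidic dione methine or the ene-dione to a strong base.

Step 13
Reactants: 28 deacetylcespitularin K
Product: 29 Cespitularin K
Conditions: Ac2O, pyridine, CH2Cl2, 0 °C to rt
Reagents that add atoms: acetic anhydride CC(=O)OC(C)=O
Why: Acetylation of the secondary allylic alcohol (esterification) should be selective because the dione cannot O-acylate without forming a cyclopentadienone enol ester, and the mild base keeps the CH between the carbonyls at its equilibrium configuration.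

**Compound list**

1 | 4-methyl hydrogen itaconate (2-methylidenebutanedioic acid 4-methyl ester) | C=C(CC(=O)OC)C(=O)O | starting material
2 | methyl 3-(hydroxymethyl)but-3-enoate | C=C(CO)CC(=O)OC | intermediate
3 | 4-methylideneoxolan-2-one | C=C1COC(=O)C1 | intermediate
4 | acetone | CC(C)=O | starting material
5 | lithium 4-methylidene-4,5-dihydrofuran-2-olate (dienolate of 3) | [Li+].[O-]C1=CC(=C)CO1 | intermediate
6 | rac-3-(2-hydroxypropan-2-yl)-4-methylideneoxolan-2-one | CC(C)(O)C1C(=C)COC1=O | intermediate
7 | rac-2-(4-methylidene-2-oxooxolan-3-yl)propan-2-yl methanesulfonate | CC(C)(OS(C)(=O)=O)C1C(=C)COC1=O | intermediate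
8 | 4-methylidene-3-(propan-2-ylidene)oxolan-2-one | CC(C)=C1C(=C)COC1=O | intermediate
9 | acrolein (prop-2-enal) | C=CC=O | starting material
10 | (5S)-5-benzyl-2,2,3-trimethyl-4-oxo-1-[(E)-prop-2-en-1-ylidene]imidazolidin-1-ium chloride | C=C/C=[N+]1\[C@@H](Cc2ccccc2)C(=O)N(C)C1(C)C.[Cl-] | intermediate
11 | iminium chloride of 12 with (5S)-5-benzyl-2,2,3-trimethylimidazolidin-4-one, ring CH (R) | CC1(C)[C@H](/C=[N+]2\[C@@H](Cc3ccccc3)C(=O)N(C)C2(C)C)CCC2=C1C(=O)OC2.[Cl-] | intermediate
12 | (6R)-7,7-dimethyl-1-oxo-1,3,4,5,6,7-hexahydroisobenzofuran-6-carbaldehyde | O=C[C@@H]1CCC2=C(C(=O)OC2)C1(C)C | intermediate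
13 | (6S)-6-ethenyl-7,7-dimethyl-4,5,6,7-tetrahydroisobenzofuran-1(3H)-one | C=C[C@@H]1CCC2=C(C(=O)OC2)C1(C)C | intermediate
14 | propadiene (allene) | C=C=C | starting material
15 | (2-bromoprop-2-en-1-yl)diisopinocampheylborane, isopinocampheyl groups from (+)-α-pinene | C=C(Br)CB([C@@H]1C[C@@H]2C[C@H]([C@H]1C)C2(C)C)[C@@H]1C[C@@H]2C[C@H]([C@H]1C)C2(C)C | intermediate
16 | diisopinocampheylborinate of 17 | C=C[C@@H](OB([C@@H]1C[C@@H]2C[C@H]([C@H]1C)C2(C)C)[C@@H]1C[C@@H]2C[C@H]([C@H]1C)C2(C)C)CC(Br)=C | intermediate
17 | (3S)-5-bromohexa-1,5-dien-3-ol | C=C[C@@H](O)CC(Br)=C | intermediate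
18 | {[(3S)-5-bromohexa-1,5-dien-3-yl]oxy}(tert-butyl)dimethylsilane | C=C[C@@H](O[Si](C)(C)C(C)(C)C)CC(Br)=C | intermediate
19 | methacrolein (2-methylprop-2-enal) | C=C(C)C=O | starting material
20 | (2E,4S)-6-bromo-4-[(tert-butyldimethylsilyl)oxy]-2-methylhepta-2,6-dienal | O=C/C(C)=C/[C@@H](O[Si](C)(C)C(C)(C)C)CC(Br)=C | intermediate
21 | tert-butyl{[(6S)-6-ethenyl-7,7-dimethyl-4,5,6,7-tetrahydroisobenzofuran-1-yl]oxy}dimethylsilane | C=C[C@@H]1CCc2coc(O[Si](C)(C)C(C)(C)C)c2C1(C)C | intermediate
22 | (6S)-3-[(2E,4S)-6-bromo-1,4-bis(tert-butyldimethylsilyloxy)-2-methylhepta-2,6-dien-1-yl]-6-ethenyl-7,7-dimethyl-4,5,6,7-tetrahydroisobenzofuran-1(3H)-one, mixture at the two new centres | C=C[C@@H]1CCC2=C(C(=O)OC2C(O[Si](C)(C)C(C)(C)C)/C(C)=C/[C@@H](O[Si](C)(C)C(C)(C)C)CC(Br)=C)C1(C)C | intermediate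
23 | (3Z,6S)-3-[(2E,4S)-6-bromo-4-(tert-butyldimethylsilyloxy)-2-methylhepta-2,6-dien-1-ylidene]-6-ethenyl-7,7-dimethyl-4,5,6,7-tetrahydroisobenzofuran-1(3H)-one | C=C[C@@H]1CCC2=C(C(=O)O/C2=C\C(C)=C\[C@@H](O[Si](C)(C)C(C)(C)C)CC(Br)=C)C1(C)C | intermediate
24 | B-alkyl-9-borabicyclo[3.3.1]nonane from 23, boron on the terminal carbon of the former ethenyl group | C1CC2CCCC(C1)B2CC[C@@H]1CCC2=C(C(=O)O/C2=C\C(C)=C\[C@@H](O[Si](C)(C)C(C)(C)C)CC(Br)=C)C1(C)C | intermediate
25 | macrocyclic ylidene butenolide: 23 with the terminal ethenyl carbon bonded to the former C–Br carbon (13-membered carbocycle; Z enol lactone; E trisubstituted alkene; exocyclic methylene; ring CH R; silyloxy carbon S) | C=C1CC[C@@H]2CCC3=C(C(=O)O/C3=C\C(C)=C\[C@@H](O[Si](C)(C)C(C)(C)C)C1)C2(C)C | intermediate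
26 | macrocyclic keto ester: methyl ester on the ring carbon beside CMe2, ketone in the 13-membered ring (ring CH R; silyloxy carbon S; E alkene) | C=C1CC[C@@H]2CCC(=C(C(=O)OC)C2(C)C)C(=O)C/C(C)=C/[C@@H](O[Si](C)(C)C(C)(C)C)C1 | intermediate
27 | tert-butyldimethylsilyl ether of deacetylcespitularin K | C=C1CC[C@@H]2CCC3=C(C(=O)[C@H](C3=O)/C(C)=C/[C@@H](O[Si](C)(C)C(C)(C)C)C1)C2(C)C | intermediate
28 | deacetylcespitularin K (free secondary allylic alcohol) | C=C1CC[C@@H]2CCC3=C(C(=O)[C@H](C3=O)/C(C)=C/[C@@H](O)C1)C2(C)C | intermediate
29 | Cespitularin K | C=C1CC[C@@H]2CCC3=C(C(=O)[C@H](C3=O)/C(C)=C/[C@@H](OC(C)=O)C1)C2(C)C | target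

**Totals and risks**

Total step count: 13. Longest linear sequence: 10 steps (steps 1–5 and 9–13).

Steps most likely to fail:

Step 4. The cycloaddition of the acyl-substituted diene with the iminium ion may be too slow, or facial control may be incomplete. The fallback sets out from 8 and comes back at 12. A Lewis-acid Diels–Alder reaction of 8 with (4S)-3-acryloyl-4-benzyloxazolidin-2-one (Et2AlCl, CH2Cl2, -78 °C) should give imide F1; the aluminium chelate fixes the s-cis acrylimide and the benzyl group covers the same face of the α-carbon as the organocatalyst does. Reductive removal of the auxiliary (LiBH4, THF/H2O, 0 °C) gives alcohol F2, and Dess–Martin oxidation returns to 12.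

Step 10. The aqueous base may open the enol lactone during the coupling, or intermolecular coupling may outrun closure of the 13-membered ring. The fallback sets out from 23 and comes back at 27, exchanging the order of ring contraction and ring closure. NaOMe in MeOH followed by acid converts 23, through keto ester F3, into open-chain dione F4. The dione is masked as its sodium enolate (NaH, THF), and 9-BBN then gives alkylborane F5. The same palladium-catalysed coupling under high dilution closes the 12-membered ring directly to 27, with no enol lactone exposed to base.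

Step 8. Cross-metathesis at the hindered allylic silyl ether may be slow, so that homodimerisation of 18 or catalyst decay at the bromoalkene takes over. The fallback sets out from 18 and comes back at 20. Selective oxidative cleavage of the monosubstituted alkene (OsO4 catalytic, NaIO4, 2,6-lutidine, dioxane/H2O; the electron-poor bromoalkene reacts more slowly) gives aldehyde F6. Wittig olefination with 2-(triphenylphosphoranylidene)propanal (toluene, 80 °C) then gives the (E)-enal 20.

Further compounds
F1 | step 4 | (4S)-4-benzyl-3-{[(6R)-7,7-dimethyl-1-oxo-1,3,4,5,6,7-hexahydroisobenzofuran-6-yl]carbonyl}oxazolidin-2-one | O=C(N1C(=O)OC[C@@H]1Cc1ccccc1)[C@@H]1CCC2=C(C(=O)OC2)C1(C)C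
F2 | step 4 | (6R)-6-(hydroxymethyl)-7,7-dimethyl-4,5,6,7-tetrahydroisobenzofuran-1(3H)-one | OC[C@@H]1CCC2=C(C(=O)OC2)C1(C)C
F3 | step 10 | open-chain keto ester from 23 (methyl ester beside CMe2; side-chain ketone; not isolated) | C=C[C@@H]1CCC(C(=O)C/C(C)=C/[C@@H](O[Si](C)(C)C(C)(C)C)CC(Br)=C)=C(C(=O)OC)C1(C)C
F4 | step 10 | open-chain 2-alkenylcyclopent-4-ene-1,3-dione (CH between the carbonyls equilibrating) | C=C[C@@H]1CCC2=C(C(=O)C(C2=O)/C(C)=C/[C@@H](O[Si](C)(C)C(C)(C)C)CC(Br)=C)C1(C)C
F5 | step 10 | B-alkyl-9-borabicyclo[3.3.1]nonane from F4 (drawn as the neutral dione) | C1CC2CCCC(C1)B2CC[C@@H]1CCC2=C(C(=O)C(C2=O)/C(C)=C/[C@@H](O[Si](C)(C)C(C)(C)C)CC(Br)=C)C1(C)C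
F6 | step 8 | (2S)-4-bromo-2-[(tert-butyldimethylsilyl)oxy]pent-4-enal | O=C[C@@H](O[Si](C)(C)C(C)(C)C)CC(Br)=C
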